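## Structural features

The target 39 (C60H42O35) is a linear chain of ten benzene rings, lettered A to J, joined by nine diaryl ether oxygens and carrying twenty-six free phenolic hydroxyls; it has no stereocentre, so no stereochemical relation has to be set. Rings B, D, F and H are phloroglucinol-type rings with oxygen at positions 1, 3 and 5 and a fourth oxygen at position 4: positions 1 and 4 carry the ether bridges, positions 3 and 5 the hydroxyls. Rings C, E, G and I are pentaoxygenated, with the two bridges on the neighbouring carbons 1 and 6 and hydroxyls at 3, 4 and 5; ring A is a 2,4,6-trihydroxyphenyl cap bound through a4 and ring J a 3,4,5-trihydroxyphenyl cap bound through j1. Each bridge of the type b4–O–c1 (also d4–O–e1, f4–O–g1, h4–O–i1) has three ortho substituents, and each bridge of the type c6–O–d1 starts from a carbon flanked by two oxygens, so neither SNAr nor metal-catalysed C–O coupling is dependable at these crowded, electron-rich carbons. The free polyphenol is sensitive to oxygen, above all in base, and its rings are prone to electrophilic attack, so the hydroxyls travel as methyl ethers and are released only in the last step under argon. The real difficulty is the regiocontrolled making of nine hindered aryl–oxygen bonds between almost identical rings without ever having to tell apart two similar free hydroxyls. The key step uses the fact that ring F has the carbon and oxygen pattern of a triketide: the oxygens on f1, f3 and f5 correspond to the C4 oxygen, the lactone carbonyl C2 and the ring oxygen at C6 of a pyran-2-one, and f4 to the exocyclic carbon on C6, so the bridges f1–O–e6 and f4–O–g1 can be made as a vinylic and an alkyl carbon–oxygen bond before the f3–f4 bond closes the benzene ring. Rings B, D and H show the same pattern and are made in the same way.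

## Logic of the disconnections

39 ⇒ 38. All twenty-four O–CH3 bonds are cut. Methyl ethers are kept to the end because 4, 9 and 15 already carry them and they survive every base, acid, organolithium and copper step. The gain is an air-stable, chromatographable precursor. The demand is a reagent that cleaves every methyl ether and none of the nine diaryl ether bridges.

38 ⇒ 36 (through 37). The f3–f4 carbon–carbon bond is cut and ring F is unfolded into the lactone ring of 36: f3 becomes the lactone carbonyl carbon, f5 the carbon on the ring oxygen, f1 the carbon bearing the e6 oxygen, f4 the exocyclic CH2. This is the cut in ring F that turns both neighbouring bridges into bonds that need no aryl carbon–oxygen coupling, and it divides the decamer near its middle. The demand is that the forward step opens the lactone, forms the C–C bond from the aryloxy-bearing carbon and does not exchange the e6 aryloxy group.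

36 ⇒ 25 + 35. The bond between the e6 oxygen and C4 of the lactone ring is cut. This separates the five-ring half from the four-ring half and makes a hindered ether by addition–elimination at a vinylogous acyl carbon. The demand is that the di-ortho-substituted phenoxide of 25 displaces the C4 bromide of 35 without opening the lactone.

35 ⇒ 34 + 3, then 3 ⇒ 2 ⇒ 1. The bond between the g1 oxygen and the CH2 group is cut, so the tri-ortho-substituted bridge f4–O–g1 is made as a simple SN2 ether. The linker 3 goes back to 1 by replacing C4–Br with C4–OH and CH2Br with CH3. The demand is chemoselectivity: the phenoxide of 34 must react at the CH2Br carbon of 3 and leave C4–Br for the next step.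

25 ⇒ 24 ⇒ 23 ⇒ 21 (through 22) ⇒ 20 + 14. Ring D has the pattern of ring F and is cut the same way: the O–CH2OCH3 bond at e6, the two O–CH3 bonds at d3 and d5, the d3–d4 carbon–carbon bond, and the bond from the c6 oxygen to C4 of the lactone. Each round adds two rings with one building block, 14. The demand is that the temporary group at e6 survives ring closure and methylation and then leaves without harm to the electron-rich rings.

20 ⇒ 19 ⇒ 18 ⇒ 16 (through 17) ⇒ 15 + 14, then 14 ⇒ 13 + 3. Ring B is cut in the same four operations, with 15 as the phenol for C4. 14 is cut at the bond between the c1 (or e1) oxygen and CH2. The gain is that one building block serves rings B–C and D–E. The demand on 13 is one free hydroxyl next to the ring hydrogen and one masked hydroxyl next to the methoxy groups.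

13 ⇒ 10 ⇒ 9 (through 11 and 12). The aryl C–OH bond of 13 is cut back to a C–H bond, and the CH2OCH3 group to the phenol 9. The masked oxygen is the original phenol oxygen and the new oxygen arrives free, so the two catechol oxygens are never both free. The demand is metalation only at the position next to the acetal oxygen.

34 ⇒ 33 ⇒ 32 ⇒ 30 (through 31) ⇒ 29 + 8, then 29 ⇒ 28 + 3. Ring H is cut like ring F: O–CH2OCH3 at g1, O–CH3 at h3 and h5, the h3–h4 bond, and the bond from the g6 oxygen to C4. Here the catechol unit 8 enters through its hindered hydroxyl and keeps the other one masked for the later union with 3.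

28 ⇒ 27 ⇒ 8 + 26, then 8 ⇒ 5 ⇒ 4 (through 6 and 7). The i6–O–j1 bridge is the only one cut as an aryl carbon–oxygen bond, on the ring J side where the carbon has no ortho substituent. 8 goes back to 4 by the same protection and directed hydroxylation as 13 from 9, with the positions of free and masked oxygen exchanged. The demand is a copper-mediated coupling of a di-ortho-substituted phenol.

## Other disconnections considered

Alternative 1: The cut runs through ring B of an A–B–C trimer (bonds b1–b6, b2–b3 and b3–b4). It leads back to the racemic 4-aryloxy-3-ethoxycyclobutenone A2, which carries ring C through its c1 oxygen, and the aryl ethynyl ether A3 of ring A.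
- Forward step: heating A2 with A3 should open the four-membered ring to a vinylketene, which adds [2+2] to the alkyne (b3–b2, b6–b1). A second ring opening and a 6π closure (b3–b4) would give the phenol A1 (Danheiser benzannulation).
- In favour: the cascade is thermal and neutral, so no nucleophile is present that could exchange an aryloxy group; on this point it is better than the chosen plan. The regiochemistry follows from the polarity of ketene and ynol ether, which equals the certainty of the pyranone route. It also delivers b3 (OH) and b5 (OEt) differentiated, which the chosen plan cannot do, although the target does not need it.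
- Against: it builds an end ring of a trimer and not the central ring of the decamer. A3 requires an ynol ether of the di-ortho-substituted phenol 15, and A2 an aryloxyketene–ethoxyacetylene cycloaddition on a ring C unit that must be made first. The ethyl ether is an extra spectator. Repeating the tactic for rings D, F and H would need ynol ethers of ever larger hindered phenols.
- Step economy: A1 is estimated at nine to ten operations from 9 and 15, against seven steps to the comparable 18 in the chosen plan (steps 1, 2, 5 to 9). Structurally both plans place the two ether oxygens before the ring exists, so they are equal there.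

Alternative 2: The cut is the c1–c6 bond of ring C in the trimer phenol A4, which has the same structure as 20. It leads back to the racemic 4-alkenyl-2,3,4-trimethoxycyclobutenone A5, obtainable in principle from a dialkyl squarate and an (E)-2-aryloxyvinyl metal reagent derived from an A–B phenol.
- Forward step: heating A5 should open the ring to a dienylketene with the alkenyl group turned inward, and 6π electrocyclisation plus enolisation would give A4 with a free hydroxyl only at c6 (Moore-type ring expansion).
- In favour: all five oxygens of ring C are placed by construction, and the only free hydroxyl is the one the next union needs. No temporary protecting group and no separately made catechol monomer are required; on these points it is better than the chosen plan, which needs 8, 13 and four MOM cleavages. It is also neutral and thermal.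
- Against: the aryloxyvinyl metal reagent must come from a b4 phenol flanked by two methoxy groups, through O-vinylation and metalation. The A–B diaryl ether then needs a hindered aryl C–O coupling, because ring B is not addressed. The tertiary alkoxide must be methylated, and the enol ether is acid-labile.
- Comparison: the tactic makes rings of the C type, the chosen one rings of the F type, so the two are complementary in structure. To reach the same compound (A4 = 20) the chosen plan needs four steps from 14 and 15, whereas the squarate route is estimated at six or more after the A–B phenol. On step economy the chosen plan is ahead; on protecting-group economy the alternative is ahead.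

Alternative 3: The cut removes five aryl C–O bonds (c4, e4, g4, i4, j4) of the pentaphenol A6 and leads back to the decamer pentaaldehyde A7.
- Forward step: H2O2 with catalytic SeO2, or mCPBA, should convert each formyl group into a formate by aryl migration, and hydrolysis would give A6 (fivefold Dakin oxidation).
- In favour: each formyl group sits para to c1, e1, g1, i1 or j1 and would activate that carbon for SNAr ether formation during assembly before being turned into oxygen. The formyl-bearing intermediates are less electron-rich and less oxidation-prone than those of the chosen plan, a point on which it is better. The Dakin reaction on di-ortho-methoxy benzaldehydes is as well founded as any step of the chosen route, and the end-game length is equal (one step, then global demethylation).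
- Against: it is a functional-group change that builds no ring and no skeletal bond. All nine bridges, including four tri-ortho-substituted ones at carbons next to an aryloxy group, must already exist in A7. Five oxidations must all go to completion in one flask. The rings formed are p-aryloxyphenols, which a peroxide can oxidise further to quinones with loss of the bridge.
- Comparison: the chosen plan solves the skeletal problem convergently with one C–C bond, whereas this one postpones it to the synthesis of A7, which is not expected to be shorter.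

Key step: step 25

Remarks on the chemistry:
- Ring letters run from the 2,4,6-trioxygenated cap (ring A) to the 3,4,5-trioxygenated cap (ring J), and lower-case locants such as b3 or e6 count each ring as set out in the first section. "A–E pentamer" and "G–J tetramer" mean these rings joined as in 39, with every hydroxyl methylated unless a free hydroxyl or a MOM ether is named.
- In 17, 22, 31 and 37 the ester carbon and the CH2–CO arm lie on the same side of C2=C3, as the lactone fixes them. Because the aryloxy group outranks that carbon arm, the CIP descriptor of this closure-competent geometry is E, not Z.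
- A 4-arenesulfonate is unsuitable as the C4 leaving group when the 6-methyl group is brominated by a radical path: the tolyl methyl group is itself benzylic, and a phenoxide can attack sulfur. Bromide is therefore used at C4 (2, 3).
- 36 and 38 correspond ring by ring to 39; both carry twenty-four methyl ethers and map onto the target without change of the skeleton.
- Assumption: 9 and 26 are treated as commercial starting materials beside 1, 4 and 15.

Step 1
Reactants: 1 4-hydroxy-6-methylpyran-2-one
Product: 2 4-bromo-6-methylpyran-2-one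
Conditions: nBu4NBr, P2O5, toluene, 100 °C
Reagents that add atoms: tetrabutylammonium bromide, CCCC[N+](CCCC)(CCCC)CCCC.[Br-]
Why: The vinylogous acid hydroxyl is activated as a phosphate ester and replaced by bromide through addition–elimination at C4 (deoxybromination of a 4-hydroxypyran-2-one).

Step 2
Reactants: 2 4-bromo-6-methylpyran-2-one
Product: 3 4-bromo-6-(bromomethyl)pyran-2-one
Conditions: NBS, AIBN (cat.), PhCF3, 85 °C
Reagents that add atoms: N-bromosuccinimide, O=C1CCC(=O)N1Br
Why: Wohl–Ziegler bromination of the methyl group, whose radical is delocalised over the pyranone diene; the C4 bromine lowers the nucleophilicity of C3 and C5 so ionic ring bromination should stay minor, and the molecule has no second benzylic C–H bond.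

Step 3
Reactants: 4 3,4,5-trimethoxyphenol
Product: 5 1,2,3-trimethoxy-5-(methoxymethoxy)benzene
Conditions: MOMCl, iPr2NEt, CH2Cl2, 0 °C to rt
Reagents that add atoms: chloromethyl methyl ether, COCCl
Why: O-Alkylation of the phenol; the methoxymethyl (MOM) group serves as temporary protecting group and as directing group for the next step.

Step 4
Reactants: 5 1,2,3-trimethoxy-5-(methoxymethoxy)benzene
Product: 8 2,3,4-trimethoxy-6-(methoxymethoxy)phenol, via the aryllithium 6 (not isolated), via the dimethyl arylboronate 7 (not isolated)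
Conditions: nBuLi, THF, 0 °C; B(OMe)3, −78 °C to rt; aq H2O2, aq NaOH, 0 °C
Reagents that add atoms: hydrogen peroxide, OO (oxygen of 8); n-butyllithium, [Li]CCCC (lithium of 6 only); trimethyl borate, COB(OC)OC (boron group of 7 only)
Why: Directed ortho metalation between the MOM ether and a methoxy group (the two such positions are equivalent), borylation and oxidative aryl migration from boron to oxygen; the new hydroxyl is the future g6 or i6 oxygen while the original phenol oxygen stays masked.

Step 5
Reactants: 9 2,3,4-trimethoxyphenol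
Product: 10 1,2,3-trimethoxy-4-(methoxymethoxy)benzene
Conditions: MOMCl, iPr2NEt, CH2Cl2, 0 °C to rt
Reagents that add atoms: chloromethyl methyl ether, COCCl
Why: O-Alkylation of the phenol, as in step 3.

Step 6
Reactants: 10 1,2,3-trimethoxy-4-(methoxymethoxy)benzene
Product: 13 3,4,5-trimethoxy-2-(methoxymethoxy)phenol, via the aryllithium 11 (not isolated), via the dimethyl arylboronate 12 (not isolated)
Conditions: nBuLi, TMEDA, THF, 0 °C; B(OMe)3, −78 °C to rt; aq H2O2, aq NaOH, 0 °C
Reagents that add atoms: hydrogen peroxide, OO (oxygen of 13); n-butyllithium, [Li]CCCC (lithium of 11 only); trimethyl borate, COB(OC)OC (boron group of 12 only)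
Why: Directed ortho metalation at the only position next to the MOM ether, a stronger director than methoxy, then borylation and oxidation; the new free hydroxyl is the future c1 or e1 oxygen and the MOM-masked one the future c6 or e6 oxygen.

Step 7
Reactants: 13 3,4,5-trimethoxy-2-(methoxymethoxy)phenol, 3 4-bromo-6-(bromomethyl)pyran-2-one
Product: 14 4-bromo-6-{[3,4,5-trimethoxy-2-(methoxymethoxy)phenoxy]methyl}pyran-2-one
Conditions: K2CO3, acetone, 0 °C to rt
Reagents that add atoms: none
Why: Williamson ether synthesis; SN2 at the primary bromide, activated like an alpha-bromo ester through the diene, should outrun addition–elimination at C4 at low temperature with a weak base and a slight excess of 3.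

Step 8
Reactants: 15 2,4,6-trimethoxyphenol, 14 4-bromo-6-{[3,4,5-trimethoxy-2-(methoxymethoxy)phenoxy]methyl}pyran-2-one
Product: 16 6-{[3,4,5-trimethoxy-2-(methoxymethoxy)phenoxy]methyl}-4-(2,4,6-trimethoxyphenoxy)pyran-2-one
Conditions: Cs2CO3, DMF, rt to 40 °C
Reagents that add atoms: none
Why: Addition–elimination of the phenoxide at C4 of a 4-bromopyran-2-one (vinylogous acyl substitution), which tolerates the two ortho methoxy groups because the electrophilic carbon is sp2 and unhindered.

Step 9
Reactants: 16 6-{[3,4,5-trimethoxy-2-(methoxymethoxy)phenoxy]methyl}-4-(2,4,6-trimethoxyphenoxy)pyran-2-one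
Product: 18 2-[3,4,5-trimethoxy-2-(methoxymethoxy)phenoxy]-5-(2,4,6-trimethoxyphenoxy)benzene-1,3-diol, via the open-chain methyl ester 17 (not isolated)
Conditions: Mg(OMe)2, MeOH–THF, 65 °C; then cold dilute aq HCl
Reagents that add atoms: magnesium dimethoxide, C[O-].C[O-].[Mg+2] (supplies the methoxy group of 17; no atom of it remains in 18)
Why: Methanolysis of the lactone gives 17, whose aryloxy-bearing ketone alpha carbon acylates on the ester carbon (Claisen cyclisation, 6-exo-trig) to close ring B; tautomerisation to the resorcinol magnesium salt drives it. MOM and methyl ethers are inert to Mg(OMe)2 and to a brief cold acidic work-up, and this run calibrates the conditions for steps 13, 20 and 25.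

Step 10
Reactants: 18 2-[3,4,5-trimethoxy-2-(methoxymethoxy)phenoxy]-5-(2,4,6-trimethoxyphenoxy)benzene-1,3-diol
Product: 19 1,3-dimethoxy-2-[3,4,5-trimethoxy-2-(methoxymethoxy)phenoxy]-5-(2,4,6-trimethoxyphenoxy)benzene
Conditions: MeI, K2CO3, DMF, rt
Reagents that add atoms: iodomethane, CI
Why: Williamson O-methylation of the two hydroxyls b3 and b5; K2CO3 in DMF favours O- over C-alkylation and leaves the MOM ether alone.

Step 11
Reactants: 19 1,3-dimethoxy-2-[3,4,5-trimethoxy-2-(methoxymethoxy)phenoxy]-5-(2,4,6-trimethoxyphenoxy)benzene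
Product: 20 6-[2,6-dimethoxy-4-(2,4,6-trimethoxyphenoxy)phenoxy]-2,3,4-trimethoxyphenol
Conditions: HCl (cat.), MeOH–THF, 45 °C
Reagents that add atoms: none
Why: Acid-catalysed acetal exchange removes the MOM group; methanol captures the methoxymethyl cation as dimethoxymethane and so keeps it away from the electron-rich rings, while aryl methyl and diaryl ethers are stable to dilute HCl.

Step 12
Reactants: 20 6-[2,6-dimethoxy-4-(2,4,6-trimethoxyphenoxy)phenoxy]-2,3,4-trimethoxyphenol, 14 4-bromo-6-{[3,4,5-trimethoxy-2-(methoxymethoxy)phenoxy]methyl}pyran-2-one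
Product: 21 4-{6-[2,6-dimethoxy-4-(2,4,6-trimethoxyphenoxy)phenoxy]-2,3,4-trimethoxyphenoxy}-6-{[3,4,5-trimethoxy-2-(methoxymethoxy)phenoxy]methyl}pyran-2-one
Conditions: Cs2CO3, DMF, 40 °C
Reagents that add atoms: none
Why: Addition–elimination of the c6 phenoxide at C4 of the bromopyranone, as in step 8.

Step 13
Reactants: 21 4-{6-[2,6-dimethoxy-4-(2,4,6-trimethoxyphenoxy)phenoxy]-2,3,4-trimethoxyphenoxy}-6-{[3,4,5-trimethoxy-2-(methoxymethoxy)phenoxy]methyl}pyran-2-one
Product: 23 A–E pentamer with free hydroxyls at d3 and d5 and a MOM ether at e6 (all other oxygens methylated), via the open-chain methyl ester 22 (not isolated)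
Conditions: Mg(OMe)2, MeOH–THF, 65 °C; then cold dilute aq HCl
Reagents that add atoms: magnesium dimethoxide, C[O-].C[O-].[Mg+2] (supplies the methoxy group of 22; no atom of it remains in 23)
Why: Lactone opening and Claisen cyclisation (6-exo-trig) as in step 9, here closing ring D between the c6 oxygen on d1 and the e1 oxygen on d4.

Step 14
Reactants: 23 A–E pentamer with free hydroxyls at d3 and d5 and a MOM ether at e6
Product: 24 A–E pentamer with all hydroxyls methylated except e6 (MOM ether)
Conditions: MeI, K2CO3, DMF, rt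
Reagents that add atoms: iodomethane, CI
Why: Williamson O-methylation of d3 and d5, as in step 10.

Step 15
Reactants: 24 A–E pentamer with all hydroxyls methylated except e6 (MOM ether)
Product: 25 A–E pentamer phenol with the only free hydroxyl at e6
Conditions: HCl (cat.), MeOH–THF, 45 °C
Reagents that add atoms: none
Why: Acid-catalysed MOM cleavage with methanol as cation trap, as in step 11.

Step 16
Reactants: 8 2,3,4-trimethoxy-6-(methoxymethoxy)phenol, 26 5-iodo-1,2,3-trimethoxybenzene
Product: 27 1,2,3-trimethoxy-5-(methoxymethoxy)-4-(3,4,5-trimethoxyphenoxy)benzene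
Conditions: CuI (cat.), picolinic acid (cat.), K3PO4, DMSO, 90 °C
Reagents that add atoms: none
Why: Ullmann diaryl ether synthesis; the CuI–picolinic acid system is suited to di-ortho-substituted phenols, and the iodide carries no ortho substituent, so the crowding lies only on the oxygen partner.

Step 17
Reactants: 27 1,2,3-trimethoxy-5-(methoxymethoxy)-4-(3,4,5-trimethoxyphenoxy)benzene
Product: 28 3,4,5-trimethoxy-2-(3,4,5-trimethoxyphenoxy)phenol
Conditions: HCl (cat.), MeOH–THF, 45 °C
Reagents that add atoms: none
Why: Acid-catalysed MOM cleavage, as in step 11; it frees the i1 hydroxyl.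

Step 18
Reactants: 28 3,4,5-trimethoxy-2-(3,4,5-trimethoxyphenoxy)phenol, 3 4-bromo-6-(bromomethyl)pyran-2-one
Product: 29 4-bromo-6-{[3,4,5-trimethoxy-2-(3,4,5-trimethoxyphenoxy)phenoxy]methyl}pyran-2-one
Conditions: K2CO3, acetone, 0 °C to rt
Reagents that add atoms: none
Why: Williamson ether synthesis at the CH2Br carbon, as in step 7.

Step 19
Reactants: 29 4-bromo-6-{[3,4,5-trimethoxy-2-(3,4,5-trimethoxyphenoxy)phenoxy]methyl}pyran-2-one, 8 2,3,4-trimethoxy-6-(methoxymethoxy)phenol
Product: 30 4-[2,3,4-trimethoxy-6-(methoxymethoxy)phenoxy]-6-{[3,4,5-trimethoxy-2-(3,4,5-trimethoxyphenoxy)phenoxy]methyl}pyran-2-one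
Conditions: Cs2CO3, DMF, 40 °C
Reagents that add atoms: none
Why: Addition–elimination of the hindered g6 phenoxide at C4, as in step 8; g1 stays masked as MOM ether.

Step 20
Reactants: 30 4-[2,3,4-trimethoxy-6-(methoxymethoxy)phenoxy]-6-{[3,4,5-trimethoxy-2-(3,4,5-trimethoxyphenoxy)phenoxy]methyl}pyran-2-one
Product: 32 5-[2,3,4-trimethoxy-6-(methoxymethoxy)phenoxy]-2-[3,4,5-trimethoxy-2-(3,4,5-trimethoxyphenoxy)phenoxy]benzene-1,3-diol, via the open-chain methyl ester 31 (not isolated)
Conditions: Mg(OMe)2, MeOH–THF, 65 °C; then cold dilute aq HCl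
Reagents that add atoms: magnesium dimethoxide, C[O-].C[O-].[Mg+2] (supplies the methoxy group of 31; no atom of it remains in 32)
Why: Lactone opening and Claisen cyclisation (6-exo-trig) as in step 9, here closing ring H.

Step 21
Reactants: 32 5-[2,3,4-trimethoxy-6-(methoxymethoxy)phenoxy]-2-[3,4,5-trimethoxy-2-(3,4,5-trimethoxyphenoxy)phenoxy]benzene-1,3-diol
Product: 33 G–J tetramer with all hydroxyls methylated except g1 (MOM ether)
Conditions: MeI, K2CO3, DMF, rt
Reagents that add atoms: iodomethane, CI
Why: Williamson O-methylation of h3 and h5, as in step 10.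

Step 22
Reactants: 33 G–J tetramer with all hydroxyls methylated except g1 (MOM ether)
Product: 34 2-{3,5-dimethoxy-4-[3,4,5-trimethoxy-2-(3,4,5-trimethoxyphenoxy)phenoxy]phenoxy}-3,4,5-trimethoxyphenol
Conditions: HCl (cat.), MeOH–THF, 45 °C
Reagents that add atoms: none
Why: Acid-catalysed MOM cleavage, as in step 11; it frees the g1 hydroxyl.

Step 23
Reactants: 34 2-{3,5-dimethoxy-4-[3,4,5-trimethoxy-2-(3,4,5-trimethoxyphenoxy)phenoxy]phenoxy}-3,4,5-trimethoxyphenol, 3 4-bromo-6-(bromomethyl)pyran-2-one
Product: 35 4-bromo-6-[(G–J tetramer aryloxy)methyl]pyran-2-one, the g1 oxygen bound to the CH2 group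
Conditions: K2CO3, acetone, 0 °C to rt
Reagents that add atoms: none
Why: Williamson ether synthesis at the CH2Br carbon, as in steps 7 and 18; it makes the future tri-ortho-substituted bridge f4–O–g1 as an alkyl aryl ether.

Step 24
Reactants: 35 4-bromo-6-[(G–J tetramer aryloxy)methyl]pyran-2-one, 25 A–E pentamer phenol with the only free hydroxyl at e6
Product: 36 4-(A–E pentamer aryloxy)-6-[(G–J tetramer aryloxy)methyl]pyran-2-one
Conditions: Cs2CO3, DMF, 40 to 50 °C
Reagents that add atoms: none
Why: Addition–elimination of the e6 phenoxide at C4 of the bromopyranone, as in steps 8, 12 and 19; it makes the future f1–O–e6 bridge as a vinylic ether.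

Step 25
Reactants: 36 4-(A–E pentamer aryloxy)-6-[(G–J tetramer aryloxy)methyl]pyran-2-one
Product: 38 decamer with free hydroxyls at f3 and f5 and all other hydroxyls as methyl ethers, via the open-chain methyl ester 37 (not isolated)
Conditions: Mg(OMe)2, MeOH–THF, 65 °C, Ar; then cold dilute aq HCl
Reagents that add atoms: magnesium dimethoxide, C[O-].C[O-].[Mg+2] (supplies the methoxy group of 37; no atom of it remains in 38)
Why: Magnesium-bound methoxide adds to the lactone carbonyl C2 of 36 and expels the enolate oxygen at C6, giving 37 with the ester carbon and the CH2–CO arm held cis on C2=C3 (descriptor E). Reversible enolisation of the ketone toward the aryloxy-bearing carbon, helped by the aryloxy group and by Mg chelation between the ketone oxygen and the g1 oxygen, lets that carbon (future f4) attack the ester carbon (future f3). Loss of methoxide gives a cyclohexadienone that tautomerises to the resorcinol and is deprotonated, which makes the closure irreversible. The closest known reaction is the base-mediated Claisen cyclisation of 3,5-dioxoalkanoate equivalents, including opened 4-oxygenated pyran-2-ones, to phloroglucinols. Ring F closes in a 6-exo-trig (enol-exo) mode; the enolate at the central CH2 could only form a four-membered ring and is a harmless resting state. No stereocentre is formed. The step needs C-acylation to beat methoxide exchange of the e6 aryloxy group and simple relactonisation: the weakly nucleophilic, chelating Mg(OMe)2, the shielding of C4 by di-ortho-substituted ring E and the aromatic sink secure this, and relactonisation only returns 36.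

Step 26
Reactants: 38 decamer with free hydroxyls at f3 and f5 and all other hydroxyls as methyl ethers
Product: 39 CNP0255890.0 (decamer with all hydroxyls free)
Conditions: BBr3 (excess), CH2Cl2, −78 °C to rt, Ar; then MeOH
Reagents that add atoms: none
Why: Lewis acid-mediated cleavage of aryl methyl ethers (bromide attacks the methyl group of the boron-complexed ether); diaryl ethers do not react, the by-products are volatile, and exclusion of air protects the polyphenol.

Compound list

1 | 4-hydroxy-6-methylpyran-2-one | Cc1cc(O)cc(=O)o1 | starting material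
2 | 4-bromo-6-methylpyran-2-one | Cc1cc(Br)cc(=O)o1 | intermediate
3 | 4-bromo-6-(bromomethyl)pyran-2-one | BrCc1cc(Br)cc(=O)o1 | intermediate
4 | 3,4,5-trimethoxyphenol | COc1cc(O)cc(OC)c1OC | starting material
5 | 1,2,3-trimethoxy-5-(methoxymethoxy)benzene | COCOc1cc(OC)c(OC)c(OC)c1 | intermediate
6 | [2,3,4-trimethoxy-6-(methoxymethoxy)phenyl]lithium | [Li]c1c(OCOC)cc(OC)c(OC)c1OC | intermediate (not isolated)
7 | dimethyl [2,3,4-trimethoxy-6-(methoxymethoxy)phenyl]boronate | COCOc1cc(OC)c(OC)c(OC)c1B(OC)OC | intermediate (not isolated)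
8 | 2,3,4-trimethoxy-6-(methoxymethoxy)phenol | COCOc1cc(OC)c(OC)c(OC)c1O | intermediate
9 | 2,3,4-trimethoxyphenol | COc1ccc(O)c(OC)c1OC | starting material
10 | 1,2,3-trimethoxy-4-(methoxymethoxy)benzene | COCOc1ccc(OC)c(OC)c1OC | intermediate
11 | [3,4,5-trimethoxy-2-(methoxymethoxy)phenyl]lithium | [Li]c1cc(OC)c(OC)c(OC)c1OCOC | intermediate (not isolated)
12 | dimethyl [3,4,5-trimethoxy-2-(methoxymethoxy)phenyl]boronate | COCOc1c(B(OC)OC)cc(OC)c(OC)c1OC | intermediate (not isolated)
13 | 3,4,5-trimethoxy-2-(methoxymethoxy)phenol | COCOc1c(O)cc(OC)c(OC)c1OC | intermediate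
14 | 4-bromo-6-{[3,4,5-trimethoxy-2-(methoxymethoxy)phenoxy]methyl}pyran-2-one | COCOc1c(OCc2cc(Br)cc(=O)o2)cc(OC)c(OC)c1OC | intermediate
15 | 2,4,6-trimethoxyphenol | COc1cc(OC)c(O)c(OC)c1 | starting material
16 | 6-{[3,4,5-trimethoxy-2-(methoxymethoxy)phenoxy]methyl}-4-(2,4,6-trimethoxyphenoxy)pyran-2-one | COCOc1c(OCc2cc(Oc3c(OC)cc(OC)cc3OC)cc(=O)o2)cc(OC)c(OC)c1OC | intermediate
17 | methyl (2E)-5-oxo-6-[3,4,5-trimethoxy-2-(methoxymethoxy)phenoxy]-3-(2,4,6-trimethoxyphenoxy)hex-2-enoate | COC(=O)/C=C(/Oc1c(OC)cc(OC)cc1OC)CC(=O)COc1cc(OC)c(OC)c(OC)c1OCOC | intermediate (not isolated)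
18 | 2-[3,4,5-trimethoxy-2-(methoxymethoxy)phenoxy]-5-(2,4,6-trimethoxyphenoxy)benzene-1,3-diol (A–B–C trimer, b3 and b5 free, c6 MOM) | COc1cc(OC)c(Oc2cc(O)c(Oc3cc(OC)c(OC)c(OC)c3OCOC)c(O)c2)c(OC)c1 | intermediate
19 | 1,3-dimethoxy-2-[3,4,5-trimethoxy-2-(methoxymethoxy)phenoxy]-5-(2,4,6-trimethoxyphenoxy)benzene | COc1cc(OC)c(Oc2cc(OC)c(Oc3cc(OC)c(OC)c(OC)c3OCOC)c(OC)c2)c(OC)c1 | intermediate
20 | 6-[2,6-dimethoxy-4-(2,4,6-trimethoxyphenoxy)phenoxy]-2,3,4-trimethoxyphenol (A–B–C phenol, free hydroxyl at c6) | COc1cc(OC)c(Oc2cc(OC)c(Oc3cc(OC)c(OC)c(OC)c3O)c(OC)c2)c(OC)c1 | intermediate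
21 | 4-{6-[2,6-dimethoxy-4-(2,4,6-trimethoxyphenoxy)phenoxy]-2,3,4-trimethoxyphenoxy}-6-{[3,4,5-trimethoxy-2-(methoxymethoxy)phenoxy]methyl}pyran-2-one | COc1cc(OC)c(Oc2cc(OC)c(Oc3cc(OC)c(OC)c(OC)c3Oc3cc(COc4cc(OC)c(OC)c(OC)c4OCOC)oc(=O)c3)c(OC)c2)c(OC)c1 | intermediate
22 | methyl (2E)-3-(A–B–C aryloxy through the c6 oxygen)-5-oxo-6-[3,4,5-trimethoxy-2-(methoxymethoxy)phenoxy]hex-2-enoate | COC(=O)/C=C(/Oc1c(OC)c(OC)c(OC)cc1Oc1c(OC)cc(Oc2c(OC)cc(OC)cc2OC)cc1OC)CC(=O)COc1cc(OC)c(OC)c(OC)c1OCOC | intermediate (not isolated)
23 | A–E pentamer, free hydroxyls at d3 and d5, MOM ether at e6, all other oxygens methylated | COc1cc(OC)c(Oc2cc(OC)c(Oc3cc(OC)c(OC)c(OC)c3Oc3cc(O)c(Oc4cc(OC)c(OC)c(OC)c4OCOC)c(O)c3)c(OC)c2)c(OC)c1 | intermediate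
24 | A–E pentamer, MOM ether at e6, all other oxygens methylated | COc1cc(OC)c(Oc2cc(OC)c(Oc3cc(OC)c(OC)c(OC)c3Oc3cc(OC)c(Oc4cc(OC)c(OC)c(OC)c4OCOC)c(OC)c3)c(OC)c2)c(OC)c1 | intermediate
25 | A–E pentamer phenol, only free hydroxyl at e6 | COc1cc(OC)c(Oc2cc(OC)c(Oc3cc(OC)c(OC)c(OC)c3Oc3cc(OC)c(Oc4cc(OC)c(OC)c(OC)c4O)c(OC)c3)c(OC)c2)c(OC)c1 | intermediate
26 | 5-iodo-1,2,3-trimethoxybenzene | COc1cc(I)cc(OC)c1OC | starting material
27 | 1,2,3-trimethoxy-5-(methoxymethoxy)-4-(3,4,5-trimethoxyphenoxy)benzene | COCOc1cc(OC)c(OC)c(OC)c1Oc1cc(OC)c(OC)c(OC)c1 | intermediate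
28 | 3,4,5-trimethoxy-2-(3,4,5-trimethoxyphenoxy)phenol (I–J phenol, free hydroxyl at i1) | Oc1cc(OC)c(OC)c(OC)c1Oc1cc(OC)c(OC)c(OC)c1 | intermediate
29 | 4-bromo-6-{[3,4,5-trimethoxy-2-(3,4,5-trimethoxyphenoxy)phenoxy]methyl}pyran-2-one | COc1cc(Oc2c(OCc3cc(Br)cc(=O)o3)cc(OC)c(OC)c2OC)cc(OC)c1OC | intermediate
30 | 4-[2,3,4-trimethoxy-6-(methoxymethoxy)phenoxy]-6-{[3,4,5-trimethoxy-2-(3,4,5-trimethoxyphenoxy)phenoxy]methyl}pyran-2-one | COCOc1cc(OC)c(OC)c(OC)c1Oc1cc(COc2cc(OC)c(OC)c(OC)c2Oc2cc(OC)c(OC)c(OC)c2)oc(=O)c1 | intermediate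
31 | methyl (2E)-5-oxo-3-[2,3,4-trimethoxy-6-(methoxymethoxy)phenoxy]-6-[3,4,5-trimethoxy-2-(3,4,5-trimethoxyphenoxy)phenoxy]hex-2-enoate | COC(=O)/C=C(/Oc1c(OCOC)cc(OC)c(OC)c1OC)CC(=O)COc1cc(OC)c(OC)c(OC)c1Oc1cc(OC)c(OC)c(OC)c1 | intermediate (not isolated)
32 | 5-[2,3,4-trimethoxy-6-(methoxymethoxy)phenoxy]-2-[3,4,5-trimethoxy-2-(3,4,5-trimethoxyphenoxy)phenoxy]benzene-1,3-diol (G–J tetramer, h3 and h5 free, g1 MOM) | COCOc1cc(OC)c(OC)c(OC)c1Oc1cc(O)c(Oc2cc(OC)c(OC)c(OC)c2Oc2cc(OC)c(OC)c(OC)c2)c(O)c1 | intermediate
33 | G–J tetramer, MOM ether at g1, all other oxygens methylated | COCOc1cc(OC)c(OC)c(OC)c1Oc1cc(OC)c(Oc2cc(OC)c(OC)c(OC)c2Oc2cc(OC)c(OC)c(OC)c2)c(OC)c1 | intermediate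
34 | 2-{3,5-dimethoxy-4-[3,4,5-trimethoxy-2-(3,4,5-trimethoxyphenoxy)phenoxy]phenoxy}-3,4,5-trimethoxyphenol (G–J phenol, free hydroxyl at g1) | Oc1cc(OC)c(OC)c(OC)c1Oc1cc(OC)c(Oc2cc(OC)c(OC)c(OC)c2Oc2cc(OC)c(OC)c(OC)c2)c(OC)c1 | intermediate
35 | 4-bromo-6-[(G–J tetramer aryloxy)methyl]pyran-2-one | O=c1cc(Br)cc(COc2cc(OC)c(OC)c(OC)c2Oc2cc(OC)c(Oc3cc(OC)c(OC)c(OC)c3Oc3cc(OC)c(OC)c(OC)c3)c(OC)c2)o1 | intermediate
36 | 4-(A–E pentamer aryloxy)-6-[(G–J tetramer aryloxy)methyl]pyran-2-one | COc1cc(OC)c(Oc2cc(OC)c(Oc3cc(OC)c(OC)c(OC)c3Oc3cc(OC)c(Oc4cc(OC)c(OC)c(OC)c4Oc4cc(COc5cc(OC)c(OC)c(OC)c5Oc5cc(OC)c(Oc6cc(OC)c(OC)c(OC)c6Oc6cc(OC)c(OC)c(OC)c6)c(OC)c5)oc(=O)c4)c(OC)c3)c(OC)c2)c(OC)c1 | intermediate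
37 | methyl (2E)-3-(A–E pentamer aryloxy)-6-(G–J tetramer aryloxy)-5-oxohex-2-enoate | COC(=O)/C=C(/Oc1c(OC)c(OC)c(OC)cc1Oc1c(OC)cc(Oc2c(OC)c(OC)c(OC)cc2Oc2c(OC)cc(Oc3c(OC)cc(OC)cc3OC)cc2OC)cc1OC)CC(=O)COc1cc(OC)c(OC)c(OC)c1Oc1cc(OC)c(Oc2cc(OC)c(OC)c(OC)c2Oc2cc(OC)c(OC)c(OC)c2)c(OC)c1 | intermediate (not isolated)
38 | decamer with free hydroxyls at f3 and f5 and all other hydroxyls as methyl ethers | COc1cc(OC)c(Oc2cc(OC)c(Oc3cc(OC)c(OC)c(OC)c3Oc3cc(OC)c(Oc4cc(OC)c(OC)c(OC)c4Oc4cc(O)c(Oc5cc(OC)c(OC)c(OC)c5Oc5cc(OC)c(Oc6cc(OC)c(OC)c(OC)c6Oc6cc(OC)c(OC)c(OC)c6)c(OC)c5)c(O)c4)c(OC)c3)c(OC)c2)c(OC)c1 | intermediate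
39 | CNP0255890.0 (decamer with all hydroxyls free) | Oc1cc(O)c(Oc2cc(O)c(Oc3cc(O)c(O)c(O)c3Oc3cc(O)c(Oc4cc(O)c(O)c(O)c4Oc4cc(O)c(Oc5cc(O)c(O)c(O)c5Oc5cc(O)c(Oc6cc(O)c(O)c(O)c6Oc6cc(O)c(O)c(O)c6)c(O)c5)c(O)c4)c(O)c3)c(O)c2)c(O)c1 | target

Total step count: 26.

Longest linear sequence: 14 steps (steps 5, 6, 7, 8, 9, 10, 11, 12, 13, 14, 15, 24, 25, 26). The branch through 34 has 13 steps (3, 4, 16 to 23, then 24 to 26).

Steps least certain to work

Step 25 (key step). Methoxide may exchange the e6 aryloxy group at C4 by conjugate addition–elimination faster than the carbon–carbon bond forms. The reaction may also stall at the chelated open-chain enolate, because the central CH2 is the more acidic site, and 36 may be poorly soluble in methanol. Fallback: from 36, open the lactone with Mg(OMe)2 at room temperature, isolate the open-chain ester 37, and close it in an aprotic medium by a titanium-mediated Claisen cyclisation (TiCl4, nBu3N, CH2Cl2, −78 to 0 °C). The Lewis acid chelates the ketone oxygen and the g1 oxygen, directs enolisation to the aryloxy-bearing carbon and activates the ester, with no free alkoxide present. The route is rejoined at 38.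

Step 23 (the same operation in steps 7 and 18). The phenoxide may attack C4–Br by addition–elimination in competition with SN2 at CH2Br, giving regioisomeric and doubly substituted ethers. Fallback: build the pyranone around the ether instead. From 34, alkylation with methyl bromoacetate and K2CO3 gives methyl (G–J tetramer aryloxy)acetate F1. Claisen condensation with the dianion of methyl acetoacetate (NaH, then nBuLi, THF, −78 °C) gives methyl 6-(G–J tetramer aryloxy)-3,5-dioxohexanoate F2. Lactonisation (DBU, toluene, reflux) gives 4-hydroxy-6-[(G–J tetramer aryloxy)methyl]pyran-2-one F3. Deoxybromination as in step 1 (nBu4NBr, P2O5) rejoins the route at 35.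

Step 24. Addition–elimination between two large partners may be slow because the e6 phenoxide is flanked by two ortho substituents. Meanwhile base may degrade 35 by deprotonation at the aryloxymethyl carbon or by lactone opening. Fallback: reverse the order of the two unions. From 25 and an excess of the robust 2 (Cs2CO3, DMF, 60 °C) make 6-methyl-4-(A–E pentamer aryloxy)pyran-2-one F4. Deprotonate its methyl group with LiN(SiMe3)2 at −78 °C and quench with CBr4 to give 6-(bromomethyl)-4-(A–E pentamer aryloxy)pyran-2-one F5. Alkylation of 34 with F5 (K2CO3, acetone) rejoins the route at 36.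

Step 16. Carbon–oxygen coupling of a di-ortho-substituted phenoxide with an electron-rich aryl iodide may be sluggish and reductive loss of iodine may compete. Fallback: make the bridge by SNAr and then convert the activating group. From 8, reaction with 4-fluoro-2,6-dimethoxybenzaldehyde (K2CO3, DMF, 110 °C) gives 2,6-dimethoxy-4-[2,3,4-trimethoxy-6-(methoxymethoxy)phenoxy]benzaldehyde F6. Dakin-type oxidation (mCPBA, CH2Cl2; then KOH, MeOH) gives 2,6-dimethoxy-4-[2,3,4-trimethoxy-6-(methoxymethoxy)phenoxy]phenol F7. Methylation (MeI, K2CO3) rejoins the route at 27.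

Step 26. Some of the methyl ethers may stay uncleaved when partly borylated intermediates precipitate from CH2Cl2, and the free polyphenol may oxidise during isolation. Fallback: from 38, treat the crude product of the BBr3 reaction with Ac2O, pyridine and DMAP to give the decamer hexacosaacetate F8. It is stable and can be purified on silica, and fractions that still carry methyl groups can be returned to BBr3. Deacetylation of pure F8 (catalytic NaOMe in degassed MeOH under argon, then acidic resin) rejoins the route at 39.

Further compounds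

F0 | step 25 | none | none
F1 | step 23 | methyl (G–J tetramer aryloxy)acetate | COC(=O)COc1cc(OC)c(OC)c(OC)c1Oc1cc(OC)c(Oc2cc(OC)c(OC)c(OC)c2Oc2cc(OC)c(OC)c(OC)c2)c(OC)c1
F2 | step 23 | methyl 6-(G–J tetramer aryloxy)-3,5-dioxohexanoate | COC(=O)CC(=O)CC(=O)COc1cc(OC)c(OC)c(OC)c1Oc1cc(OC)c(Oc2cc(OC)c(OC)c(OC)c2Oc2cc(OC)c(OC)c(OC)c2)c(OC)c1
F3 | step 23 | 4-hydroxy-6-[(G–J tetramer aryloxy)methyl]pyran-2-one | O=c1cc(O)cc(COc2cc(OC)c(OC)c(OC)c2Oc2cc(OC)c(Oc3cc(OC)c(OC)c(OC)c3Oc3cc(OC)c(OC)c(OC)c3)c(OC)c2)o1
F4 | step 24 | 6-methyl-4-(A–E pentamer aryloxy)pyran-2-one | Cc1cc(Oc2c(OC)c(OC)c(OC)cc2Oc2c(OC)cc(Oc3c(OC)c(OC)c(OC)cc3Oc3c(OC)cc(Oc4c(OC)cc(OC)cc4OC)cc3OC)cc2OC)cc(=O)o1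
F5 | step 24 | 6-(bromomethyl)-4-(A–E pentamer aryloxy)pyran-2-one | BrCc1cc(Oc2c(OC)c(OC)c(OC)cc2Oc2c(OC)cc(Oc3c(OC)c(OC)c(OC)cc3Oc3c(OC)cc(Oc4c(OC)cc(OC)cc4OC)cc3OC)cc2OC)cc(=O)o1
F6 | step 16 | 2,6-dimethoxy-4-[2,3,4-trimethoxy-6-(methoxymethoxy)phenoxy]benzaldehyde | COCOc1cc(OC)c(OC)c(OC)c1Oc1cc(OC)c(C=O)c(OC)c1
F7 | step 16 | 2,6-dimethoxy-4-[2,3,4-trimethoxy-6-(methoxymethoxy)phenoxy]phenol | COCOc1cc(OC)c(OC)c(OC)c1Oc1cc(OC)c(O)c(OC)c1
F8 | step 26 | decamer hexacosaacetate (every hydroxyl of 39 acetylated) | CC(=O)Oc1cc(OC(C)=O)c(Oc2cc(OC(C)=O)c(Oc3cc(OC(C)=O)c(OC(C)=O)c(OC(C)=O)c3Oc3cc(OC(C)=O)c(Oc4cc(OC(C)=O)c(OC(C)=O)c(OC(C)=O)c4Oc4cc(OC(C)=O)c(Oc5cc(OC(C)=O)c(OC(C)=O)c(OC(C)=O)c5Oc5cc(OC(C)=O)c(Oc6cc(OC(C)=O)c(OC(C)=O)c(OC(C)=O)c6Oc6cc(OC(C)=O)c(OC(C)=O)c(OC(C)=O)c6)c(OC(C)=O)c5)c(OC(C)=O)c4)c(OC(C)=O)c3)c(OC(C)=O)c2)c(OC(C)=O)c1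
A1 | alternative 1 | 2-[2-(benzyloxy)-3,4,5-trimethoxyphenoxy]-3-ethoxy-5-(2,4,6-trimethoxyphenoxy)phenol | COc1cc(OC)c(Oc2cc(O)c(Oc3cc(OC)c(OC)c(OC)c3OCc3ccccc3)c(OCC)c2)c(OC)c1
A2 | alternative 1 | 4-[2-(benzyloxy)-3,4,5-trimethoxyphenoxy]-3-ethoxycyclobut-2-en-1-one (racemic) | CCOC1=CC(=O)C1Oc1cc(OC)c(OC)c(OC)c1OCc1ccccc1
A3 | alternative 1 | 2-(ethynyloxy)-1,3,5-trimethoxybenzene | C#COc1c(OC)cc(OC)cc1OC
A4 | alternative 2 | 6-[2,6-dimethoxy-4-(2,4,6-trimethoxyphenoxy)phenoxy]-2,3,4-trimethoxyphenol | COc1cc(OC)c(Oc2cc(OC)c(Oc3cc(OC)c(OC)c(OC)c3O)c(OC)c2)c(OC)c1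
A5 | alternative 2 | 4-{(E)-2-[2,6-dimethoxy-4-(2,4,6-trimethoxyphenoxy)phenoxy]ethenyl}-2,3,4-trimethoxycyclobut-2-en-1-one (racemic) | COC1=C(OC)C(OC)(/C=C/Oc2c(OC)cc(Oc3c(OC)cc(OC)cc3OC)cc2OC)C1=O
A6 | alternative 3 | decamer with free hydroxyls at c4, e4, g4, i4 and j4 and all other hydroxyls as methyl ethers | COc1cc(OC)c(Oc2cc(OC)c(Oc3cc(OC)c(O)c(OC)c3Oc3cc(OC)c(Oc4cc(OC)c(O)c(OC)c4Oc4cc(OC)c(Oc5cc(OC)c(O)c(OC)c5Oc5cc(OC)c(Oc6cc(OC)c(O)c(OC)c6Oc6cc(OC)c(O)c(OC)c6)c(OC)c5)c(OC)c4)c(OC)c3)c(OC)c2)c(OC)c1
A7 | alternative 3 | decamer pentaaldehyde with formyl groups at c4, e4, g4, i4 and j4 and all hydroxyls as methyl ethers | COc1cc(OC)c(Oc2cc(OC)c(Oc3cc(OC)c(C=O)c(OC)c3Oc3cc(OC)c(Oc4cc(OC)c(C=O)c(OC)c4Oc4cc(OC)c(Oc5cc(OC)c(C=O)c(OC)c5Oc5cc(OC)c(Oc6cc(OC)c(C=O)c(OC)c6Oc6cc(OC)c(C=O)c(OC)c6)c(OC)c5)c(OC)c4)c(OC)c3)c(OC)c2)c(OC)c1
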